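Ask how much of the first end groups stands as links at the end of a flask whose reagent is being eaten, and reckon it by hand before any integrator does.

first end groups 0.050 M; second end groups 0.0490 M (in portions, 3); protic impurity 0.0500 M; time 25 h; the portions of second end groups follow each other after 2.5 h, the first at the start

- share of the first end groups used up at 25 h
- links at 25 h, in percent of the first end groups charged

    first end groups + second end groups ⇌ links + by-product (K1 = 1.2, k1 = 1200 /M/h)
    second end groups + protic impurity → quenched reagent (k2 = 5.8 /M/h)

Follow one molecule of second end groups: at its first fork, coupling beats quenching 207 to one as charged, because the coupling rate constant times the first end groups far exceeds the quench rate constant times the impurity, so it becomes a link. But a link can fall back and a quench cannot, so count in fractions of the first end groups charged and take the net reagent N, second end groups charged minus protic impurity charged, −0.0200. With h the impurity left, each quench takes one of each, so reagent on hand, links y plus free reagent b, is T = h + N, and y squared over the unused share times b stays at 1.2.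

Let h fall each hour by h·b/τ, with τ = 3.45 h. Put y and h for T and one for the unused share, so b is h squared over 1.2 and the inverse square of h climbs steadily. Start the clock at the last portion, 5.00 h, with h whole: h reaches 0.306, T 0.286, and the equilibrium gives y = 22.9 %. The weak link is the square law, so reforge it: replace 0.833 by b over T squared from that estimate, 0.694. Then h is 0.332, T 0.312, and I commit to 24.6 % for both answers, since each link uses one first end group.

The forecast, a little higher, gives 25.9 % and 25.9 %, holding of step 1 that “it stays at equilibrium while the quench slowly drains the reagent”.

The flask gives 25.8 % and 25.8 %. Left to 250 h, this flask holds 8.37 % of links with 11.0 % of the impurity left, and N puts reagent on hand there at 9.00 %; N is below zero, the impurity outnumbering the reagent, which makes second end groups the limiting reagent of the quench.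

In the neighbour flask with 0.20 M of second end groups, all else as in the recipe, N is 3.00, and putting h at zero makes T equal to N, so the equilibrium gives 77.5 %. Computed, that neighbour flask holds 77.5 % of links at 25.0 h with 0 % of the impurity left.

(The constants stand for no real mixture.)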